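**Retrosynthetic overview**
- The C2 stereocentre is set last: a chiral phosphoric acid controls hydride delivery to the planar 2-aryl-chroman-2-ylium ion formed from a racemic C2 silyl ketal.
- Key disconnection: one thermal operation forms ring C (o-quinone methide + silyl enol ether oxa-[4+2]) and ring D (aryl propargyl ether Claisen / 1,5-H shift / oxa-6π). The same heating moves the O-tert-prenyl group to C2' by aromatic Claisen.
- Cascade partners: 2,4-dihydroxybenzyl alcohol (ring A) and the silyl enol ether of 3-O-(1,1-dimethylallyl)-4-O-(1,1-dimethylpropargyl)acetophenone (ring B).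
- Ring order: A and B are bought; C and D form together; the stereocentre follows.

Assumption: flavan C2 is S, as the SMILES encodes. The sense of induction in step 7 cannot be predicted, so the catalyst antipode that gives 2S is used.

**Step 1**
Reactants: 1, 2-methylbut-3-en-2-ol; 2, di-tert-butyl dicarbonate
Product: 3, tert-butyl (2-methylbut-3-en-2-yl) carbonate
Conditions: n-BuLi (1.05 equiv), THF, −78 → 0 °C; then 2, 0 °C → rt
Reagents that add atoms: 2, di-tert-butyl dicarbonate, CC(C)(C)OC(=O)OC(=O)OC(C)(C)C
Why: O-acylation of the lithium tertiary alkoxide by Boc2O gives the mixed carbonate (alkoxide acylation; no stereocentre).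

**Step 2**
Reactants: 4, 3,4-dihydroxyacetophenone; 5, 3-chloro-3-methylbut-1-yne
Product: 6, 1-[3-hydroxy-4-(2-methylbut-3-yn-2-yloxy)phenyl]ethan-1-one
Conditions: 5 (1.3 equiv), K2CO3 (1.05 equiv), KI (1 equiv), CuI (5 mol%), acetone, 50 °C, N2
Reagents that add atoms: 5, 3-chloro-3-methylbut-1-yne, CC(C)(Cl)C#C
Why: Cu-catalysed propargylic etherification; one equivalent of weak base ionises only the 4-OH (para to acetyl, several pKa units more acidic than the 3-OH), so only O4 is alkylated.

**Step 3**
Reactants: 6; 3
Product: 7, 1-[3-(2-methylbut-3-en-2-yloxy)-4-(2-methylbut-3-yn-2-yloxy)phenyl]ethan-1-one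
Conditions: 3 (1.5 equiv), Pd(PPh3)4 (3 mol%), THF, 0 °C, about 2 h, quenched at full conversion
Reagents that add atoms: 3, tert-butyl (2-methylbut-3-en-2-yl) carbonate, C=CC(C)(C)OC(=O)OC(C)(C)C (delivers C5H9; CO2 and t-BuOH are lost)
Why: Tsuji–Trost decarboxylative O-allylation; the released tert-butoxide forms the phenoxide, which attacks the more substituted terminus of the 1,1-dimethyl-π-allyl palladium under kinetic control to give the tertiary ether, and the allylic carbonate ionises far faster than the aryl propargyl ether.

**Step 4**
Reactants: 7
Product: 9, tert-butyl(dimethyl){[1-(3-(2-methylbut-3-en-2-yloxy)-4-(2-methylbut-3-yn-2-yloxy)phenyl)ethenyl]oxy}silane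
Conditions: 8 (1.2 equiv), Et3N (2 equiv), CH2Cl2, 0 °C; NaHCO3 work-up, Et3N-washed silica
Reagents that add atoms: 8, tert-butyldimethylsilyl triflate, CC(C)(C)[Si](C)(C)OS(=O)(=O)C(F)(F)F
Why: Soft enolisation and O-silylation of the methyl ketone (only one enol ether is possible); the amine buffer protects the acid-labile tertiary ethers and leaves the alkyne C–H alone.

**Step 5**
Reactants: 10, 2,4-dihydroxybenzaldehyde
Product: 11, 2,4-dihydroxybenzyl alcohol (4-(hydroxymethyl)benzene-1,3-diol)
Conditions: NaBH4, THF–H2O, 0 °C; pH 7 work-up, used immediately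
Reagents that add atoms: none
Why: Borohydride reduction of the aldehyde; the product self-condenses on storage or with acid, so it is used fresh.

**Step 6 (key step)**
Reactants: 9; 11
Product: 12, rac-2-[(tert-butyldimethylsilyl)oxy]-2-[8-hydroxy-2,2-dimethyl-7-(3-methylbut-2-en-1-yl)-2H-chromen-6-yl]-3,4-dihydro-2H-chromen-7-ol
Conditions: 11 (1.3 equiv, added over 3 h), 2,6-lutidine (0.2 equiv), 4 Å MS, o-xylene, 140 °C, 14 h
Reagents that add atoms: none (all atoms come from 9 and 11; H2O is lost)
Why: Proposed new method: three individually known thermal pericyclic reactions are run concurrently: (i) 11 loses water to the o-quinone methide, which undergoes inverse-demand oxa-Diels–Alder addition with the silyl enol ether (far more nucleophilic than any other alkene or arene present) to close ring C as the 7-hydroxy C2 silyl ketal; (ii) the 4'-O-propargyl ether undergoes aromatic Claisen rearrangement to C5' (its only free ortho position), then 1,5-H shift and oxa-6π closure to the 2,2-dimethylchromene (ring D); (iii) the 3'-O-(1,1-dimethylallyl) ether undergoes aromatic Claisen rearrangement to C2' (its only free ortho position), giving the prenyl group and the free 3'-OH; the closest known reactions are thermal o-quinone methide/enol ether cycloadditions and the Claisen routes to dimethylchromenes and o-prenylphenols, and the C2 configuration of 12 is irrelevant because it is erased in step 7.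

**Step 7**
Reactants: 12
Product: 13, kazinol B, (2S)-2-[8-hydroxy-2,2-dimethyl-7-(3-methylbut-2-en-1-yl)-2H-chromen-6-yl]-3,4-dihydro-2H-chromen-7-ol
Conditions: (R)-TRIP (10 mol%), Hantzsch ester (1.5 equiv), 4 Å MS, toluene, 0 °C → rt
Reagents that add atoms: none (the Hantzsch ester delivers only H)
Why: Proposed new method: the chiral phosphoric acid ionises the silyl ketal to a 2-aryl-chroman-2-ylium/chiral phosphate ion pair (stabilised by O1 and the p-alkoxyaryl group), and the phosphate-bound Hantzsch ester delivers hydride to the Re face of C2 to give 2S from both enantiomers of 12; the closest known reactions are phosphoric acid/Hantzsch ester transfer hydrogenations of 2-arylquinolines, benzoxazines and benzopyrylium ions and chiral-anion-controlled additions to cyclic oxocarbenium ions; the prenyl and chromene alkenes and the phenols are inert to this ionic reduction, any ring-opened hydroxy-ketone or 4H-chromene form of 12 funnels to the same cation, and the (S)-catalyst is used if the sense is opposite.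

**Compound list**
1 | 2-methylbut-3-en-2-ol | C=CC(C)(C)O | starting material
2 | di-tert-butyl dicarbonate | CC(C)(C)OC(=O)OC(=O)OC(C)(C)C | starting material
3 | tert-butyl (2-methylbut-3-en-2-yl) carbonate | C=CC(C)(C)OC(=O)OC(C)(C)C | intermediate
4 | 3,4-dihydroxyacetophenone | CC(=O)c1ccc(O)c(O)c1 | starting material
5 | 3-chloro-3-methylbut-1-yne | CC(C)(Cl)C#C | starting material
6 | 1-[3-hydroxy-4-(2-methylbut-3-yn-2-yloxy)phenyl]ethan-1-one | CC(=O)c1ccc(OC(C)(C)C#C)c(O)c1 | intermediate
7 | 1-[3-(2-methylbut-3-en-2-yloxy)-4-(2-methylbut-3-yn-2-yloxy)phenyl]ethan-1-one | CC(=O)c1ccc(OC(C)(C)C#C)c(OC(C)(C)C=C)c1 | intermediate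
8 | tert-butyldimethylsilyl triflate | CC(C)(C)[Si](C)(C)OS(=O)(=O)C(F)(F)F | starting material
9 | TBS enol ether of 7 | C=C(O[Si](C)(C)C(C)(C)C)c1ccc(OC(C)(C)C#C)c(OC(C)(C)C=C)c1 | intermediate
10 | 2,4-dihydroxybenzaldehyde | O=Cc1ccc(O)cc1O | starting material
11 | 2,4-dihydroxybenzyl alcohol | OCc1ccc(O)cc1O | intermediate
12 | racemic C2 silyl ketal (rings A–D complete) | CC(C)=CCc1c(C2(O[Si](C)(C)C(C)(C)C)CCc3ccc(O)cc3O2)cc2c(c1O)OC(C)(C)C=C2 | intermediate
13 | kazinol B, (2S) | CC(C)=CCc1c([C@@H]2CCc3ccc(O)cc3O2)cc2c(c1O)OC(C)(C)C=C2 | target

**Totals**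
Total steps: 7. Longest linear sequence: 5 (steps 2 → 3 → 4 → 6 → 7).

**Three steps most likely to fail**
1. Step 6. The quinone methide may oligomerise or alkylate phenolic rings, the enol ether may be protodesilylated, and the Claisen events may be incomplete.
   Fallback: make the C3–C4 bond by benzylating the enolate of 7 with a 2,4-bis(silyloxy)benzyl bromide. After desilylation, heat for the two aryl-ether Claisen events, then close ring C in step 7 by reductive hemiketal cyclisation instead of cycloaddition.
2. Step 7. The ee may be low, or the ketal may simply ring-open.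
   Fallback: hydrolyse 12 to the open-chain hydroxy ketone and reduce it to the (R)-carbinol by Noyori asymmetric transfer hydrogenation (Ru–TsDPEN, HCO2H/Et3N). Close ring C by Mitsunobu etherification with inversion to give 2S.
3. Step 3. The phenol is hindered, so the linear prenyl ether may form, and Pd may ionise the propargyl ether.
   Fallback: reverse the order. Alkylate the dianion of 4 at the more nucleophilic 3-phenoxide with 5 under Cu catalysis, semi-hydrogenate with Lindlar catalyst to the 3-O-tert-prenyl ether, then propargylate the 4-OH with 5 under Cu catalysis, which tolerates hindered phenols.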